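**Plan**

1. The target is an oxolane in which C3 and C4 are the α-carbons of two 2,4-dihydroxyphenyl ketones (a 1,4-diketone) and C2 and C5 are the oxygen-bearing benzylic carbons β to them: two β-hydroxy-dihydrochalcone (aldol) units joined α to α, which is the bond an oxidative enolate coupling makes.
2. Retrosynthesis: the ring C2–O bond is cut first (back to a C2-symmetric 1,4-diol of opposite configuration at that carbon), then the C3–C4 bond, then the aldol C–C bond of each identical half.
3. Forward: one (R)-aldol is made by a catalytic asymmetric Mukaiyama aldol addition, and two molecules are tied through their carbinol oxygens by a diisopropylsilylene bridge (O–Si–O, not in the target).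
4. Oxidative coupling of the tethered bis-enolate closes a temporary seven-membered 1,3,2-dioxasilepane by the C3–C4 bond and sets both new centres, all-trans, by relay from the carbinol centres.
5. Silicon is excised and the oxolane closed by Mitsunobu cyclodehydration with inversion at one of the two equivalent carbinols, which turns the symmetric all-trans array into the 2,3-cis/3,4-trans/4,5-trans array; pivalates on the 4-oxyphenyl rings keep this substitution from ionising.
6. All stereochemistry stems from one catalyst-set centre used twice; benzyl ethers and pivalates are removed last.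

Key step: step 5

Remark: the Re-face preference assumed for the catalyst of step 3 is taken by analogy with simple aryl enol silanes and aryl aldehydes; if 6 proves to be S, the catalyst from (R)-tryptophan is used.
Remark: C2–C5 denote the oxolane carbons of the target throughout; the target is (2S,3R,4R,5R).

**Route**

Step 1
Reactants: 1 4-hydroxybenzaldehyde
Product: 2 4-formylphenyl pivalate
Conditions: pivaloyl chloride, Et3N, 4-(dimethylamino)pyridine (DMAP, cat.), CH2Cl2, 0 °C to rt
Reagents that add atoms: pivaloyl chloride CC(C)(C)C(=O)Cl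
Why: DMAP-catalysed O-acylation of the phenol is routine; the pivalate is chosen because it makes the ring a poor cation-stabilising group for step 7 and withstands the amide base of step 5.

Step 2
Reactants: 3 1-[2,4-bis(benzyloxy)phenyl]ethan-1-one
Product: 4 {1-[2,4-bis(benzyloxy)phenyl]ethenyl}oxy(trimethyl)silane
Conditions: Me3SiOTf, Et3N, CH2Cl2, 0 °C
Reagents that add atoms: trimethylsilyl trifluoromethanesulfonate C[Si](C)(C)OS(=O)(=O)C(F)(F)F
Why: Soft enolisation and O-silylation of a methyl ketone with a single enolisable position (silyl enol ether formation) gives the nucleophile for the Mukaiyama aldol addition.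

Step 3
Reactants: 4 {1-[2,4-bis(benzyloxy)phenyl]ethenyl}oxy(trimethyl)silane; 2 4-formylphenyl pivalate
Product: 6 4-[(1R)-3-[2,4-bis(benzyloxy)phenyl]-1-hydroxy-3-oxopropyl]phenyl pivalate, via O-trimethylsilyl aldol 5 (not isolated)
Conditions: (4S)-2-butyl-4-(1H-indol-3-ylmethyl)-3-(4-methylbenzenesulfonyl)-1,3,2-oxazaborolidin-5-one (20 mol%), EtCN, −78 °C; then 1 M HCl, THF, 0 °C
Reagents that add atoms: none
Why: Catalytic enantioselective Mukaiyama aldol addition, in which the boron Lewis acid binds the aldehyde and its indole ring screens one face so that the enol silane should add to the Re face and set the (R)-carbinol centre, the silyl ether formed by silyl transfer being cleaved on acidic work-up.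

Step 4
Reactants: 6 4-[(1R)-3-[2,4-bis(benzyloxy)phenyl]-1-hydroxy-3-oxopropyl]phenyl pivalate (two molecules)
Product: 7 bis{(1R)-3-[2,4-bis(benzyloxy)phenyl]-3-oxo-1-[4-(pivaloyloxy)phenyl]propoxy}di(propan-2-yl)silane
Conditions: iPr2SiCl2 (0.5 equiv), imidazole, DMAP (cat.), DMF, 0 °C to rt
Reagents that add atoms: dichlorodi(propan-2-yl)silane CC(C)[Si](Cl)(Cl)C(C)C
Why: Two-fold O-silylation of the secondary alcohol gives the bis(alkoxy)silane tether without touching the stereocentre, and because the minor (S)-alcohol ends up mostly in the separable meso (R,S) bis-ether the C2-symmetric product should be of higher enantiomeric purity than 6 (statistical amplification on dimerisation).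

Step 5
Reactants: 7 bis{(1R)-3-[2,4-bis(benzyloxy)phenyl]-3-oxo-1-[4-(pivaloyloxy)phenyl]propoxy}di(propan-2-yl)silane
Product: 9 (4R,5R,6R,7R)-5,6-bis[2,4-bis(benzyloxy)benzoyl]-2,2-di(propan-2-yl)-4,7-bis[4-(pivaloyloxy)phenyl]-1,3,2-dioxasilepane, via dilithium bis(Z-enolate) 8 (not isolated)
Conditions: LiN(SiMe3)2 (2.3 equiv), THF, −78 °C, substrate added to base at high dilution; then CuCl2 (2.5 equiv) in DMF, −78 to −40 °C; aq. NH4Cl
Reagents that add atoms: none
Why: Two-fold deprotonation gives the bis(Z-enolate) 8, one enolate is oxidised by divalent copper to an α-keto radical (or copper enolate) that attacks the α-carbon of the second enolate, and a second equivalent of CuCl2 oxidises the resulting ketyl to the 1,4-diketone. The closest known reaction type is the intramolecular oxidative coupling of ketone dienolates by CuCl2, run here through a temporary bis(alkoxy)silane tether. The ring closed is the seven-membered 1,3,2-dioxasilepane, in 7-exo-trig mode with respect to the attacked enolate double bond. Each new centre is controlled by the neighbouring carbinol carbon: allylic 1,3-strain in the Z-enolate holds the carbinol hydrogen in the enolate plane, so the bridge oxygen lies on one face and the aryl group on the other, and the tethered partner can only arrive syn to oxygen and anti to aryl, which puts each aroyl group trans to the adjacent aryl group and, the two carbinols being homochiral, trans to each other (5R,6R from 4R,7R). The step needs ring closure to outrun β-elimination of silanolate and intermolecular coupling, which the low temperature, the lithium enolate, high dilution and the two isopropyl groups on silicon are meant to secure. Each ketone has a single enolisable position, so only the wanted α,α′ bond can form, and the all-trans product is also the expected thermodynamic isomer should the new centres equilibrate.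

Step 6
Reactants: 9 (4R,5R,6R,7R)-5,6-bis[2,4-bis(benzyloxy)benzoyl]-2,2-di(propan-2-yl)-4,7-bis[4-(pivaloyloxy)phenyl]-1,3,2-dioxasilepane
Product: 10 (2R,3R)-1,4-bis[2,4-bis(benzyloxy)phenyl]-2,3-bis{(R)-hydroxy[4-(pivaloyloxy)phenyl]methyl}butane-1,4-dione
Conditions: HF·pyridine, pyridine, THF, 0 °C
Reagents that add atoms: none
Why: Fluoride cleavage of the two Si–O bonds of the dialkoxysilane under buffered, non-basic conditions should release the diol without retro-aldol cleavage or epimerisation, the electron-poor pivaloyloxyphenyl carbinols being inert to ionisation.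

Step 7
Reactants: 10 (2R,3R)-1,4-bis[2,4-bis(benzyloxy)phenyl]-2,3-bis{(R)-hydroxy[4-(pivaloyloxy)phenyl]methyl}butane-1,4-dione
Product: 11 (2S,3R,4R,5R)-3,4-bis[2,4-bis(benzyloxy)benzoyl]-2,5-bis[4-(pivaloyloxy)phenyl]oxolane
Conditions: PPh3, diisopropyl azodicarboxylate (DIAD, added slowly), toluene, 0 °C to rt
Reagents that add atoms: none
Why: Mitsunobu cyclodehydration of a 1,4-diol, in which one hydroxyl is activated as the alkoxyphosphonium ion and displaced by the other in a 5-exo-tet SN2 closure, so that the attacked carbinol carbon is inverted (R to S) and its aryl group becomes cis to the neighbouring aroyl group, while the C2 symmetry of 10 makes both hydroxyls lead to the same product and the pivalate-deactivated ring suppresses the competing SN1 path.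

Step 8
Reactants: 11 (2S,3R,4R,5R)-3,4-bis[2,4-bis(benzyloxy)benzoyl]-2,5-bis[4-(pivaloyloxy)phenyl]oxolane
Product: 12 (2S,3R,4R,5R)-3,4-bis(2,4-dihydroxybenzoyl)-2,5-bis[4-(pivaloyloxy)phenyl]oxolane
Conditions: H2 (1 atm), 10% Pd/C, EtOAc–THF, rt
Reagents that add atoms: none
Why: Heterogeneous hydrogenolysis of the four aryl benzyl ethers under neutral conditions touches no stereocentre, and the ring C–O bonds (benzylic to electron-poor rings) and the emerging hydrogen-bonded 2-hydroxyaryl ketones are expected to be reduced far more slowly.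

Step 9
Reactants: 12 (2S,3R,4R,5R)-3,4-bis(2,4-dihydroxybenzoyl)-2,5-bis[4-(pivaloyloxy)phenyl]oxolane
Product: 13 (2S,3R,4R,5R)-3,4-bis(2,4-dihydroxybenzoyl)-2,5-bis(4-hydroxyphenyl)oxolane (CNP0237262.2)
Conditions: K2CO3, MeOH, 0 °C to rt, short exposure; then aq. NaH2PO4
Reagents that add atoms: none
Why: Base-promoted methanolysis (transesterification) of the two aryl pivalates, during which the 2,4-dihydroxyphenyl ketones are present as phenolates, which lowers the acidity of the hydrogens at C3 and C4 and so should guard against epimerisation and β-elimination of the ring oxygen.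

**Compound list**

1 | 4-hydroxybenzaldehyde | O=Cc1ccc(O)cc1 | starting material
2 | 4-formylphenyl pivalate | CC(C)(C)C(=O)Oc1ccc(C=O)cc1 | intermediate
3 | 1-[2,4-bis(benzyloxy)phenyl]ethan-1-one | CC(=O)c1ccc(OCc2ccccc2)cc1OCc1ccccc1 | starting material
4 | {1-[2,4-bis(benzyloxy)phenyl]ethenyl}oxy(trimethyl)silane | C=C(O[Si](C)(C)C)c1ccc(OCc2ccccc2)cc1OCc1ccccc1 | intermediate
5 | 4-[(1R)-3-[2,4-bis(benzyloxy)phenyl]-3-oxo-1-(trimethylsilyloxy)propyl]phenyl pivalate | C[Si](C)(C)O[C@@H](c1ccc(OC(=O)C(C)(C)C)cc1)CC(=O)c1ccc(OCc2ccccc2)cc1OCc1ccccc1 | intermediate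
6 | 4-[(1R)-3-[2,4-bis(benzyloxy)phenyl]-1-hydroxy-3-oxopropyl]phenyl pivalate | O[C@@H](c1ccc(OC(=O)C(C)(C)C)cc1)CC(=O)c1ccc(OCc2ccccc2)cc1OCc1ccccc1 | intermediate
7 | bis{(1R)-3-[2,4-bis(benzyloxy)phenyl]-3-oxo-1-[4-(pivaloyloxy)phenyl]propoxy}di(propan-2-yl)silane | CC(C)[Si](C(C)C)(O[C@@H](c1ccc(OC(=O)C(C)(C)C)cc1)CC(=O)c1ccc(OCc2ccccc2)cc1OCc1ccccc1)O[C@@H](c1ccc(OC(=O)C(C)(C)C)cc1)CC(=O)c1ccc(OCc2ccccc2)cc1OCc1ccccc1 | intermediate
8 | dilithium bis(Z-enolate) of 7 | CC(C)[Si](C(C)C)(O[C@@H](c1ccc(OC(=O)C(C)(C)C)cc1)/C=C(\O[Li])c1ccc(OCc2ccccc2)cc1OCc1ccccc1)O[C@@H](c1ccc(OC(=O)C(C)(C)C)cc1)/C=C(\O[Li])c1ccc(OCc2ccccc2)cc1OCc1ccccc1 | intermediate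
9 | (4R,5R,6R,7R)-5,6-bis[2,4-bis(benzyloxy)benzoyl]-2,2-di(propan-2-yl)-4,7-bis[4-(pivaloyloxy)phenyl]-1,3,2-dioxasilepane | CC(C)[Si]1(C(C)C)O[C@@H](c2ccc(OC(=O)C(C)(C)C)cc2)[C@H](C(=O)c2ccc(OCc3ccccc3)cc2OCc2ccccc2)[C@@H](C(=O)c2ccc(OCc3ccccc3)cc2OCc2ccccc2)[C@H](c2ccc(OC(=O)C(C)(C)C)cc2)O1 | intermediate
10 | (2R,3R)-1,4-bis[2,4-bis(benzyloxy)phenyl]-2,3-bis{(R)-hydroxy[4-(pivaloyloxy)phenyl]methyl}butane-1,4-dione | O[C@@H](c1ccc(OC(=O)C(C)(C)C)cc1)[C@H](C(=O)c1ccc(OCc2ccccc2)cc1OCc1ccccc1)[C@@H](C(=O)c1ccc(OCc2ccccc2)cc1OCc1ccccc1)[C@@H](O)c1ccc(OC(=O)C(C)(C)C)cc1 | intermediate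
11 | (2S,3R,4R,5R)-3,4-bis[2,4-bis(benzyloxy)benzoyl]-2,5-bis[4-(pivaloyloxy)phenyl]oxolane | O=C(c1ccc(OCc2ccccc2)cc1OCc1ccccc1)[C@@H]1[C@@H](C(=O)c2ccc(OCc3ccccc3)cc2OCc2ccccc2)[C@H](c2ccc(OC(=O)C(C)(C)C)cc2)O[C@@H]1c1ccc(OC(=O)C(C)(C)C)cc1 | intermediate
12 | (2S,3R,4R,5R)-3,4-bis(2,4-dihydroxybenzoyl)-2,5-bis[4-(pivaloyloxy)phenyl]oxolane | O=C(c1ccc(O)cc1O)[C@@H]1[C@@H](C(=O)c2ccc(O)cc2O)[C@H](c2ccc(OC(=O)C(C)(C)C)cc2)O[C@@H]1c1ccc(OC(=O)C(C)(C)C)cc1 | intermediate
13 | (2S,3R,4R,5R)-3,4-bis(2,4-dihydroxybenzoyl)-2,5-bis(4-hydroxyphenyl)oxolane | O=C(c1ccc(O)cc1O)[C@@H]1[C@@H](C(=O)c2ccc(O)cc2O)[C@H](c2ccc(O)cc2)O[C@@H]1c1ccc(O)cc1 | target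

**Count and risks**

Total steps: 9. Longest linear sequence: 8 steps (step 1 or step 2, then steps 3 to 9).

Steps most likely to fail:

1. Step 5. The lithium enolate may lose silanolate by β-elimination, couple intermolecularly, be α-chlorinated by CuCl2, or close with poor facial selectivity. Fallback: setting out from 7, soft enolisation (Me3SiOTf, Et3N, CH2Cl2, 0 °C) gives the bis(trimethylsilyl enol ether) F1. This is oxidised with (NH4)2Ce(NO3)6 and NaHCO3 in MeCN at −20 °C, so that the C–C bond forms by radical-cation coupling of the two tethered enol silanes without any basic enolate. The route is rejoined at 9.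

2. Step 7. The activated hydroxyl may be lost by β-elimination toward the α-arylidene ketone, a ketone oxygen may take part (dihydrofuran formation or retention), or the carbinol may partly ionise. Fallback: activation is separated from ring closure and kept free of any species basic enough for elimination. Setting out from 10, (MeSO2)2O and 2,6-di-tert-butylpyridine in CH2Cl2 at −40 °C give the monomethanesulfonate F2 with retention, which on warming is displaced by the free hydroxyl with inversion. The route is rejoined at 11.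

3. Step 3. The ortho-substituted enol silane may give low enantioselectivity or the opposite sense of induction, or may be hydrolysed before it adds. Fallback: enantiocontrol is moved from catalysis to separation. Setting out from 4 and 2, catalytic Sc(OTf)3 in CH2Cl2 at −78 °C gives the racemic silyl ether, that is 5 together with its enantiomer, the (S)-O-trimethylsilyl aldol F3. Acidic work-up gives racemic aldol, that is 6 together with the (S)-aldol F4, which is resolved by preparative chromatography on a chiral stationary phase. The route is rejoined at 6.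

Further compounds
F1 | step 5 | bis[(Z)-trimethylsilyl enol ether] of 7 | CC(C)[Si](C(C)C)(O[C@@H](c1ccc(OC(=O)C(C)(C)C)cc1)/C=C(\O[Si](C)(C)C)c1ccc(OCc2ccccc2)cc1OCc1ccccc1)O[C@@H](c1ccc(OC(=O)C(C)(C)C)cc1)/C=C(\O[Si](C)(C)C)c1ccc(OCc2ccccc2)cc1OCc1ccccc1
F2 | step 7 | monomethanesulfonate of 10 | CS(=O)(=O)O[C@@H](c1ccc(OC(=O)C(C)(C)C)cc1)[C@H](C(=O)c1ccc(OCc2ccccc2)cc1OCc1ccccc1)[C@@H](C(=O)c1ccc(OCc2ccccc2)cc1OCc1ccccc1)[C@@H](O)c1ccc(OC(=O)C(C)(C)C)cc1
F3 | step 3 | 4-[(1S)-3-[2,4-bis(benzyloxy)phenyl]-3-oxo-1-(trimethylsilyloxy)propyl]phenyl pivalate | C[Si](C)(C)O[C@H](c1ccc(OC(=O)C(C)(C)C)cc1)CC(=O)c1ccc(OCc2ccccc2)cc1OCc1ccccc1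
F4 | step 3 | 4-[(1S)-3-[2,4-bis(benzyloxy)phenyl]-1-hydroxy-3-oxopropyl]phenyl pivalate | O[C@H](c1ccc(OC(=O)C(C)(C)C)cc1)CC(=O)c1ccc(OCc2ccccc2)cc1OCc1ccccc1
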